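**Retrosynthetic overview**
1. The target is reached by enzymatic separation of the two ring diastereomers formed from cyclobutenyl acetate 21 in a one-pot anionic 4π ring opening / 6π electrocyclisation / enolate hydroxylation. This makes the whole cyclohexenone (enone, cis C4‑OAc/C5‑chain pair, C6‑OH) from a cyclobutene by taking up the two alkenyl carbons.
2. Enabling feature: in 21 the four‑membered ring C1(OH)(alkenyl)–C2(CH3)=C3H–C4H(OAc) carries the C1–O and C4–O bonds trans. On deprotonation both oxygens can rotate outward when the C1–C4 σ bond opens, and the C1 alkenyl group is forced inward, giving a cisoid 3‑oxido‑1,3,5‑hexatriene.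
3. 21 comes from trans‑diol 20, this from hydroxycyclobutenone 19 (Luche reduction), and 19 from semisquarate 15 (from diisopropyl squarate 13) by 1,2‑addition of tetraenyllithium 16, then MeLi, then hydrolytic carbonyl transposition.
4. Stannane 12 comes from a Julia–Kocienski union of sulfone 7 (from (S)‑3‑bromo‑2‑methylpropan‑1‑ol by Z‑Wittig) with stannyl dienal 10 (from (2E)‑3‑methylpent‑2‑en‑4‑yn‑1‑ol).
5. Ring order: the only ring is formed last (step 12), by four‑ to six‑membered ring expansion.

Key step: step 12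

Abbreviations: Tet = (1E,3E,5E,7R,8Z)‑3,7,11‑trimethyldodeca‑1,3,5,8‑tetraen‑1‑yl; SC = (2E,4E,6R,7Z)‑6,10‑dimethylundeca‑2,4,7‑trien‑2‑yl; PT = 1‑phenyl‑1H‑tetrazol‑5‑yl. Ring locants in the text are those of the cyclohexenone (C1 = C=O, C2 = C–CH3, C3 = CH, C4 = CH–OAc, C5 = CH–SC, C6 = CH–OH; side‑chain stereocentre = C6′); the target is 4S,5R,6R,6′R.

Assumption: the 6π closure runs through a planar triene whose only stereocentre is the remote C6′, so no facial bias is expected; 17–24 are therefore treated as near‑equal pairs of diastereomers differing only in ring centres that step 12 erases (one is drawn), and the absolute configuration of the ring is secured by the enzymatic step 13.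

Step 1
Reactants: 1 (S)-3-bromo-2-methylpropan-1-ol
Product: 2 (S)-(3-hydroxy-2-methylpropyl)triphenylphosphonium bromide
Conditions: PPh3, MeCN, reflux
Reagents that add atoms: triphenylphosphine, c1ccc(cc1)P(c1ccccc1)c1ccccc1
Why: SN2 quaternisation of the primary bromide by the phosphine; the stereocentre is not touched.

Step 2
Reactants: 2 (S)-(3-hydroxy-2-methylpropyl)triphenylphosphonium bromide; 3 3-methylbutanal
Product: 5 (2R,3Z)-2,6-dimethylhept-3-en-1-ol, via oxido ylide 4 (not isolated)
Conditions: NaHMDS (2.1 equiv), THF, 0 °C; then 3, −78 °C to rt; aq NH4Cl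
Reagents that add atoms: none
Why: Wittig olefination with a non‑stabilised ylide under salt‑free conditions should give the Z alkene; the stereocentre is β to phosphorus and cannot epimerise (S becomes R only through CIP priorities).

Step 3
Reactants: 5 (2R,3Z)-2,6-dimethylhept-3-en-1-ol
Product: 6 5-{[(2R,3Z)-2,6-dimethylhept-3-en-1-yl]sulfanyl}-1-phenyl-1H-tetrazole
Conditions: PT‑SH, PPh3, DIAD, THF, 0 °C to rt
Reagents that add atoms: 1-phenyl-1H-tetrazole-5-thiol, Sc1nnnn1-c1ccccc1
Why: Mitsunobu thioetherification of an unhindered primary alcohol; the stereocentre is one carbon away and unaffected.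

Step 4
Reactants: 6 5-{[(2R,3Z)-2,6-dimethylhept-3-en-1-yl]sulfanyl}-1-phenyl-1H-tetrazole
Product: 7 5-{[(2R,3Z)-2,6-dimethylhept-3-en-1-yl]sulfonyl}-1-phenyl-1H-tetrazole
Conditions: 30% H2O2, (NH4)6Mo7O24·4H2O (cat.), EtOH, 0 °C to rt
Reagents that add atoms: hydrogen peroxide, OO
Why: molybdate‑catalysed oxidation of sulfide to sulfone, which should be chemoselective over the isolated 1,2‑disubstituted alkene.

Step 5
Reactants: 8 (2E)-3-methylpent-2-en-4-yn-1-ol
Product: 9 (2E,4E)-3-methyl-5-(tributylstannyl)penta-2,4-dien-1-ol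
Conditions: Bu3SnH, PdCl2(PPh3)2 (cat.), THF, 0 °C
Reagents that add atoms: tributyltin hydride, CCCC[SnH](CCCC)CCCC
Why: Pd‑catalysed syn hydrostannation of the terminal alkyne of a conjugated enyne should place tin at the terminus and give the E alkenylstannane.

Step 6
Reactants: 9 (2E,4E)-3-methyl-5-(tributylstannyl)penta-2,4-dien-1-ol
Product: 10 (2E,4E)-3-methyl-5-(tributylstannyl)penta-2,4-dienal
Conditions: MnO2, CH2Cl2, rt
Reagents that add atoms: none
Why: MnO2 oxidation of a primary allylic alcohol to the enal without touching the alkenylstannane or the alkene geometry.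

Step 7
Reactants: 7 5-{[(2R,3Z)-2,6-dimethylhept-3-en-1-yl]sulfonyl}-1-phenyl-1H-tetrazole; 10 (2E,4E)-3-methyl-5-(tributylstannyl)penta-2,4-dienal
Product: 12 tributyl[(1E,3E,5E,7R,8Z)-3,7,11-trimethyldodeca-1,3,5,8-tetraen-1-yl]stannane, via metalated sulfone 11 (not isolated)
Conditions: KHMDS, DME, −78 °C; then 10, −78 °C to rt; aq NH4Cl
Reagents that add atoms: none
Why: Julia–Kocienski olefination of a PT sulfone with an unsaturated aldehyde should give the new C5=C6 bond E; the stereocentre is β to sulfur and is not deprotonated.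

Step 8
Reactants: 13 diisopropyl squarate
Product: 15 3-isopropoxycyclobut-3-ene-1,2-dione, via 4-hydroxy-2,3-diisopropoxycyclobut-2-en-1-one 14 (not isolated)
Conditions: LiAlH(OtBu)3, THF, −20 °C; then 6 M HCl, CH2Cl2, rt
Reagents that add atoms: none
Why: mono 1,2‑reduction of the squarate followed by acid‑promoted loss of isopropanol from the vinylogous hemiacetal, a known entry to semisquarates.

Step 9
Reactants: 12 tributyl[(1E,3E,5E,7R,8Z)-3,7,11-trimethyldodeca-1,3,5,8-tetraen-1-yl]stannane; 15 3-isopropoxycyclobut-3-ene-1,2-dione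
Product: 19 4-hydroxy-3-methyl-4-Tet-cyclobut-2-en-1-one, via tetraenyllithium 16 (not isolated), via lithium alkoxide adduct 17 (not isolated), via dilithium diolate 18 (not isolated)
Conditions: n‑BuLi, THF, −78 °C; 15, −78 °C; MeLi, −78 °C; 1 M HCl (aq), −78 to 0 °C
Reagents that add atoms: methyllithium, [Li]C; water, O
Why: tin–lithium exchange with retention of alkene geometry, 1,2‑addition to the more electrophilic (non‑vinylogous‑ester) carbonyl of 15, a second 1,2‑addition of MeLi to the remaining carbonyl, and acid hydrolysis of the enol ether with 1,3‑carbonyl transposition (Stork–Danheiser type) should give 19; its carbinol centre forms without control, which does not matter because step 12 erases it.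

Step 10
Reactants: 19 4-hydroxy-3-methyl-4-Tet-cyclobut-2-en-1-one
Product: 20 (1R*,4R*)-2-methyl-1-Tet-cyclobut-2-ene-1,4-diol
Conditions: NaBH4, CeCl3·7H2O, MeOH, −78 °C
Reagents that add atoms: none
Why: Luche 1,2‑reduction; hydride should attack the face of the planar cyclobutenone that carries the small tertiary OH (anti to the bulky Tet group, possibly helped by Ce chelation), which sets the new secondary OH trans to the tertiary OH.

Step 11
Reactants: 20 (1R*,4R*)-2-methyl-1-Tet-cyclobut-2-ene-1,4-diol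
Product: 21 (1R*,4R*)-4-hydroxy-3-methyl-4-Tet-cyclobut-2-en-1-yl acetate
Conditions: Ac2O (1.1 equiv), Et3N, DMAP (cat.), CH2Cl2, −20 °C
Reagents that add atoms: acetic anhydride, CC(=O)OC(C)=O
Why: DMAP‑catalysed acylation should discriminate cleanly between the secondary and the tertiary alcohol; no stereocentre is affected.

Step 12
Reactants: 21 (1R*,4R*)-4-hydroxy-3-methyl-4-Tet-cyclobut-2-en-1-yl acetate
Product: 25 4,5-cis-5,6-trans-4-acetoxy-6-hydroxy-2-methyl-5-SC-cyclohex-2-en-1-one (both ring-enantiomeric forms; 6′R), via potassium alkoxide 22 (not isolated), via oxido-hexatriene 23 (not isolated), via cyclohexadienolate 24 (not isolated)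
Conditions: KHMDS (1.05 equiv), THF, −78 to −30 °C; then −78 °C, 2‑(phenylsulfonyl)‑3‑phenyloxaziridine; AcOH, −78 °C
Reagents that add atoms: 2-(phenylsulfonyl)-3-phenyloxaziridine, O=S(=O)(c1ccccc1)N1OC1c1ccccc1
Why: Deprotonation gives cyclobutenolate 22, whose C1–C4 σ bond opens in a thermally allowed conrotatory 4π process in which the trans‑disposed O− (C1) and OAc (C4) both rotate outward and the alkenyl group is forced inward, giving 3‑oxido‑hexatriene 23 with an E enol‑acetate terminus; 23 then closes by a thermal disrotatory 6π electrocyclisation (bond between the former cyclobutene C4 and the alkenyl β‑carbon) to dienolate 24, a two‑carbon ring expansion driven by release of cyclobutene strain, and 24 is hydroxylated at C6 by the N‑sulfonyloxaziridine. The closest known reaction type is the oxy‑anion‑accelerated electrocyclic opening of 1‑alkenylcyclobut‑2‑en‑1‑olates with ensuing 6π closure to cyclohexenones, here joined to the standard oxaziridine hydroxylation of a potassium enolate. The six‑membered ring is closed in the 6π‑disrotatory mode, which turns the two outward terminal substituents (OAc from the E enol acetate, the dienyl chain from the E alkenyl group) cis on C4 and C5. The C6 hydroxyl should enter anti to the adjacent C5 substituent (and to the C4 acetate on the same face), giving the 5,6‑trans relationship. Because 23 is planar apart from the remote C6′ centre, both disrotatory senses should be used about equally, so 25 is expected as a near‑equal pair of the target and its 4R,5S,6S ring diastereomer, which step 13 separates. The step needs torquoselectivity (secured by the trans 1,4‑dioxygen pattern from step 10), 6π rather than 8π closure (secured by the E alkenyl bond, which keeps the termini of the extended tetraene apart) and survival of the acetate (the alkoxide is trans to it on the four‑membered ring, and one equivalent of a hindered amide base is used at low temperature).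

Step 13
Reactants: 25 4,5-cis-5,6-trans-4-acetoxy-6-hydroxy-2-methyl-5-SC-cyclohex-2-en-1-one (both ring-enantiomeric forms; 6′R)
Product: 26 (1S,5R,6R)-5-hydroxy-3-methyl-4-oxo-6-[(2E,4E,6R,7Z)-6,10-dimethylundeca-2,4,7-trien-2-yl]cyclohex-2-en-1-yl acetate
Conditions: Burkholderia cepacia lipase (immobilised), vinyl acetate, MTBE, 30 °C; chromatography
Reagents that add atoms: none
Why: lipase‑catalysed kinetic resolution by transesterification; the two components are mirror images at all three ring centres, and the enzyme should acetylate the C6 carbinol of the 4R,5S,6S isomer (the arrangement with the large C5 side and the medium carbonyl side that lipases usually accept) and leave 26 untouched, to be separated from the diacetate.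

**Compound list**
1 | (S)-3-bromo-2-methylpropan-1-ol | OC[C@H](C)CBr | starting material
2 | (S)-(3-hydroxy-2-methylpropyl)triphenylphosphonium bromide | OC[C@H](C)C[P+](c1ccccc1)(c1ccccc1)c1ccccc1.[Br-] | intermediate
3 | 3-methylbutanal | CC(C)CC=O | starting material
4 | sodium (S)-2-methyl-3-(triphenyl-λ5-phosphanylidene)propan-1-olate (oxido ylide) | [Na+].[O-]C[C@H](C)C=P(c1ccccc1)(c1ccccc1)c1ccccc1 | intermediate
5 | (2R,3Z)-2,6-dimethylhept-3-en-1-ol | OC[C@H](C)/C=C\CC(C)C | intermediate
6 | 5-{[(2R,3Z)-2,6-dimethylhept-3-en-1-yl]sulfanyl}-1-phenyl-1H-tetrazole | c1ccc(cc1)-n1nnnc1SC[C@H](C)/C=C\CC(C)C | intermediate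
7 | 5-{[(2R,3Z)-2,6-dimethylhept-3-en-1-yl]sulfonyl}-1-phenyl-1H-tetrazole | c1ccc(cc1)-n1nnnc1S(=O)(=O)C[C@H](C)/C=C\CC(C)C | intermediate
8 | (2E)-3-methylpent-2-en-4-yn-1-ol | C#C/C(C)=C/CO | starting material
9 | (2E,4E)-3-methyl-5-(tributylstannyl)penta-2,4-dien-1-ol | CCCC[Sn](CCCC)(CCCC)/C=C/C(C)=C/CO | intermediate
10 | (2E,4E)-3-methyl-5-(tributylstannyl)penta-2,4-dienal | CCCC[Sn](CCCC)(CCCC)/C=C/C(C)=C/C=O | intermediate
11 | potassium salt of α-metalated sulfone 7 | [K+].c1ccc(cc1)-n1nnnc1S(=O)(=O)[CH-][C@H](C)/C=C\CC(C)C | intermediate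
12 | tributyl[(1E,3E,5E,7R,8Z)-3,7,11-trimethyldodeca-1,3,5,8-tetraen-1-yl]stannane | CCCC[Sn](CCCC)(CCCC)/C=C/C(C)=C/C=C/[C@H](C)/C=C\CC(C)C | intermediate
13 | diisopropyl squarate (3,4-diisopropoxycyclobut-3-ene-1,2-dione) | CC(C)OC1=C(OC(C)C)C(=O)C1=O | starting material
14 | 4-hydroxy-2,3-diisopropoxycyclobut-2-en-1-one | CC(C)OC1=C(OC(C)C)C(O)C1=O | intermediate
15 | 3-isopropoxycyclobut-3-ene-1,2-dione | CC(C)OC1=CC(=O)C1=O | intermediate
16 | [(1E,3E,5E,7R,8Z)-3,7,11-trimethyldodeca-1,3,5,8-tetraen-1-yl]lithium | [Li]/C=C/C(C)=C/C=C/[C@H](C)/C=C\CC(C)C | intermediate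
17 | lithium 2-isopropoxy-4-oxo-1-Tet-cyclobut-2-en-1-olate (both C1 epimers) | [Li+].CC(C)OC1=CC(=O)C1([O-])/C=C/C(C)=C/C=C/[C@H](C)/C=C\CC(C)C | intermediate
18 | dilithium 3-isopropoxy-1-methyl-2-Tet-cyclobut-3-ene-1,2-diolate (stereoisomer mixture) | [Li+].[Li+].CC(C)OC1=CC(C)([O-])C1([O-])/C=C/C(C)=C/C=C/[C@H](C)/C=C\CC(C)C | intermediate
19 | 4-hydroxy-3-methyl-4-Tet-cyclobut-2-en-1-one (both C4 epimers) | CC1=CC(=O)C1(O)/C=C/C(C)=C/C=C/[C@H](C)/C=C\CC(C)C | intermediate
20 | (1R*,4R*)-2-methyl-1-Tet-cyclobut-2-ene-1,4-diol (trans diol; 1R,4R form drawn) | CC1=C[C@@H](O)[C@@]1(O)/C=C/C(C)=C/C=C/[C@H](C)/C=C\CC(C)C | intermediate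
21 | (1R*,4R*)-4-hydroxy-3-methyl-4-Tet-cyclobut-2-en-1-yl acetate (1R,4R form drawn) | CC1=C[C@@H](OC(C)=O)[C@@]1(O)/C=C/C(C)=C/C=C/[C@H](C)/C=C\CC(C)C | intermediate
22 | potassium alkoxide of 21 | [K+].CC1=C[C@@H](OC(C)=O)[C@@]1([O-])/C=C/C(C)=C/C=C/[C@H](C)/C=C\CC(C)C | intermediate
23 | potassium (1E,3E,5E,7E,9E,11R,12Z)-1-acetoxy-3,7,11,15-tetramethylhexadeca-1,3,5,7,9,12-hexaen-4-olate | [K+].CC(=O)O/C=C/C(C)=C(/[O-])\C=C\C(C)=C\C=C\[C@H](C)/C=C\CC(C)C | intermediate
24 | potassium 4,5-cis-4-acetoxy-2-methyl-5-SC-cyclohexa-1(6),2-dien-1-olate (4S,5S form drawn) | [K+].CC(=O)O[C@H]1C=C(C)C([O-])=C[C@H]1/C(C)=C/C=C/[C@H](C)/C=C\CC(C)C | intermediate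
25 | 4,5-cis-5,6-trans-4-acetoxy-6-hydroxy-2-methyl-5-SC-cyclohex-2-en-1-one, pair of the 4S,5R,6R and 4R,5S,6S ring diastereomers (6′R) | CC(=O)O[C@H]1C=C(C)C(=O)[C@H](O)[C@H]1/C(C)=C/C=C/[C@H](C)/C=C\CC(C)C.CC(=O)O[C@@H]1C=C(C)C(=O)[C@@H](O)[C@@H]1/C(C)=C/C=C/[C@H](C)/C=C\CC(C)C | intermediate
26 | (1S,5R,6R)-5-hydroxy-3-methyl-4-oxo-6-[(2E,4E,6R,7Z)-6,10-dimethylundeca-2,4,7-trien-2-yl]cyclohex-2-en-1-yl acetate | CC(=O)O[C@H]1C=C(C)C(=O)[C@H](O)[C@H]1/C(C)=C/C=C/[C@H](C)/C=C\CC(C)C | target

**Step count and risks**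
Total steps: 13. Longest linear sequence: 10 steps (1, 2, 3, 4, 7, 9, 10, 11, 12, 13).

Steps most likely to fail:

1. Step 12. The acetate may be lost or transferred (acyl migration onto the enolate carbon) during the basic cascade, or the open‑chain enolate may be oxidised before ring closure. The fallback carries the C4 oxygen through the ring expansion as a silyl ether and introduces the acetate afterwards. It sets out from 20 and comes back at 25. The secondary hydroxyl of 20 would be silylated (TESCl, imidazole, CH2Cl2, −20 °C) to the triethylsilyl ether F1. The same KHMDS/oxaziridine sequence on F1 should give the 4‑triethylsilyloxy‑6‑hydroxy enone F2. Silylation of the C6 hydroxyl (TBSOTf, 2,6‑lutidine) would give the bis‑silyl ether F3, selective methanolysis of the triethylsilyl group (PPTS, MeOH, 0 °C) the C4 alcohol F4, and acetylation (Ac2O, pyridine, DMAP) the acetate F5. HF·pyridine would then free the C6 hydroxyl and return the route to 25.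

2. Step 13. The lipase may discriminate poorly between the two ring diastereomers, or react too slowly at the hindered C6 carbinol. The fallback replaces the enzyme by separation of covalent diastereomers. It sets out from 25 and comes back at 26. The C6 hydroxyl of both components would be esterified with (S)‑2‑methoxy‑2‑phenylacetic acid (DCC, DMAP, CH2Cl2) to the mandelate F6 of the target series and the mandelate F7 of the 4R,5S,6S series. These differ at three ring centres relative to the auxiliary and should separate on silica. Mild Lewis‑acid methanolysis of the activated α‑methoxy ester of F6 (Yb(OTf)3, MeOH, 0 °C), which should leave the C4 acetate intact, would give 26.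

3. Step 9. The vicinal dialkoxide may open electrocyclically before the quench, or the tertiary bis‑allylic alcohol may ionise during the acidic hydrolysis. The fallback is stepwise with isolation and protection instead of the one‑pot dianion route. It sets out from 12 (with 15) and comes back at 19. After tin–lithium exchange and addition to 15, an NH4Cl quench would allow isolation of the hydroxy enone F8. Silylation (TMSCl, imidazole, DMF, 0 °C) would give the trimethylsilyl ether F9. Addition of MeLi/CeCl3 (THF, −78 °C) would give the tertiary alcohol F10, and treatment of F10 with dilute oxalic acid in wet THF at 0 °C should remove the silyl group and transpose the carbonyl to give 19.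

Further compounds
F1 | step 12 | (1R*,4R*)-2-methyl-1-Tet-4-(triethylsilyloxy)cyclobut-2-en-1-ol | CC1=C[C@@H](O[Si](CC)(CC)CC)[C@@]1(O)/C=C/C(C)=C/C=C/[C@H](C)/C=C\CC(C)C
F2 | step 12 | 4,5-cis-5,6-trans-6-hydroxy-2-methyl-5-SC-4-(triethylsilyloxy)cyclohex-2-en-1-one (both ring forms; one drawn) | CC[Si](CC)(CC)O[C@H]1C=C(C)C(=O)[C@H](O)[C@H]1/C(C)=C/C=C/[C@H](C)/C=C\CC(C)C
F3 | step 12 | 4,5-cis-5,6-trans-6-(tert-butyldimethylsilyloxy)-2-methyl-5-SC-4-(triethylsilyloxy)cyclohex-2-en-1-one | CC[Si](CC)(CC)O[C@H]1C=C(C)C(=O)[C@H](O[Si](C)(C)C(C)(C)C)[C@H]1/C(C)=C/C=C/[C@H](C)/C=C\CC(C)C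
F4 | step 12 | 4,5-cis-5,6-trans-6-(tert-butyldimethylsilyloxy)-4-hydroxy-2-methyl-5-SC-cyclohex-2-en-1-one | O[C@H]1C=C(C)C(=O)[C@H](O[Si](C)(C)C(C)(C)C)[C@H]1/C(C)=C/C=C/[C@H](C)/C=C\CC(C)C
F5 | step 12 | 4,5-cis-5,6-trans-4-acetoxy-6-(tert-butyldimethylsilyloxy)-2-methyl-5-SC-cyclohex-2-en-1-one | CC(=O)O[C@H]1C=C(C)C(=O)[C@H](O[Si](C)(C)C(C)(C)C)[C@H]1/C(C)=C/C=C/[C@H](C)/C=C\CC(C)C
F6 | step 13 | C6 (S)-2-methoxy-2-phenylacetate of 26 | CC(=O)O[C@H]1C=C(C)C(=O)[C@H](OC(=O)[C@@H](OC)c2ccccc2)[C@H]1/C(C)=C/C=C/[C@H](C)/C=C\CC(C)C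
F7 | step 13 | C6 (S)-2-methoxy-2-phenylacetate of the 4R,5S,6S ring diastereomer of 26 | CC(=O)O[C@@H]1C=C(C)C(=O)[C@@H](OC(=O)[C@@H](OC)c2ccccc2)[C@@H]1/C(C)=C/C=C/[C@H](C)/C=C\CC(C)C
F8 | step 9 | 4-hydroxy-3-isopropoxy-4-Tet-cyclobut-2-en-1-one | CC(C)OC1=CC(=O)C1(O)/C=C/C(C)=C/C=C/[C@H](C)/C=C\CC(C)C
F9 | step 9 | 3-isopropoxy-4-Tet-4-(trimethylsilyloxy)cyclobut-2-en-1-one | CC(C)OC1=CC(=O)C1(O[Si](C)(C)C)/C=C/C(C)=C/C=C/[C@H](C)/C=C\CC(C)C
F10 | step 9 | 3-isopropoxy-1-methyl-4-Tet-4-(trimethylsilyloxy)cyclobut-2-en-1-ol | CC(C)OC1=CC(C)(O)C1(O[Si](C)(C)C)/C=C/C(C)=C/C=C/[C@H](C)/C=C\CC(C)C
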